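## Retrosynthetic overview

1. Target ⇒ (S)-pinostrobin + two molecules of the salicyl alcohol "arm": twofold o-quinone-methide C-benzylation at C6 and C8, done last, no ring formed.
2. (S)-Pinostrobin ⇒ a 6-(4-hydroxy-2-oxo-4-phenylbutyl)-4-methoxy-2-pyrone: in one flask the carbinol oxygen takes over C6 of the pyrone (ring C, stereocentre retained) and the released acid closes ring A by C-acylation. The pyrone is a masked triketide that already carries the 7-OMe.
3. Pyrone hydroxy ketone ⇒ 4-methoxy-6-methyl-2-pyrone + ethyl (S)-3-hydroxy-3-phenylpropanoate (vinylogous Claisen; chirality bought).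
4. Arm ⇒ 5-(chloromethyl)salicylaldehyde + 4-bromophenol (Br blocks para, so Friedel–Crafts is ortho-only), then CHO reduction and debromination.
5. Ring order: C, then A, in the same operation; ring B and the four phenol rings come from starting materials.

Assumption: ethyl (3S)-3-hydroxy-3-phenylpropanoate of ≥98% ee is bought as a catalogue chemical; the target is (2S), as read from the SMILES.

## Route

Step 1
Reactants: 1 4-methoxy-6-methyl-2H-pyran-2-one; 2 ethyl (3S)-3-hydroxy-3-phenylpropanoate
Product: 4 6-[(4S)-4-hydroxy-2-oxo-4-phenylbutyl]-4-methoxy-2H-pyran-2-one, via 6-(lithiomethyl)-4-methoxy-2H-pyran-2-one 3 (not isolated)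
Conditions: 1 (3.3 equiv), LDA (3.2 equiv), THF, −78 °C, 30 min; then 2 (1.0 equiv), −78 → −20 °C; 1 M HCl to pH 4
Reagents that add atoms: none
Why: Vinylogous crossed Claisen condensation: LDA deprotonates the 6-methyl group to the extended dienolate 3, which is C-acylated by the ester; the excess anion first takes the OH proton and finally the acidic product, which stops over-addition and retro-aldol, and the existing stereocentre is not involved (precedent type: Claisen condensations of lithium enolates with unprotected β-hydroxy esters).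

Step 2 (key step)
Reactants: 4 6-[(4S)-4-hydroxy-2-oxo-4-phenylbutyl]-4-methoxy-2H-pyran-2-one
Product: 7 (S)-pinostrobin [(2S)-5-hydroxy-7-methoxy-2-phenylchroman-4-one], via dihydropyranone acid 5 (not isolated), via mixed trifluoroacetic anhydride 6 (not isolated)
Conditions: TFA–CH2Cl2 (1:4), 0 °C → rt until 4 is consumed; then TFAA (1.5 equiv), 0 °C → rt; aq NaHCO3
Reagents that add atoms: none
Why: Proposed new method: in TFA the carbinol oxygen adds to C6 of the protonated pyrone and the enol-lactone oxygen leaves as a carboxylic acid (a vinylogous transesterification), giving dihydropyranone 5 (ring C) without ever breaking the C–O bond of the stereocentre, so S is retained; the (E)-β-methoxyacrylic acid, held cis to the ring by the former pyrone double bond, is then activated as mixed anhydride 6 and C-acylates the nucleophilic C5 of the vinylogous ester, and the dienone tautomerises to the phenol (ring A); the closest known reactions are the TFA cyclodehydration of δ-hydroxy-β-diketones to 2,3-dihydro-4H-pyran-4-ones, base-mediated 2-pyrone → acylphloroglucinol ring transformations and anhydride-mediated cycloaromatisation of dienoic acids (Stobbe-type benzannulation).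

Step 3
Reactants: 8 5-(chloromethyl)-2-hydroxybenzaldehyde; 9 4-bromophenol
Product: 10 5-(5-bromo-2-hydroxybenzyl)-2-hydroxybenzaldehyde
Conditions: 9 (6 equiv, melt), ZnCl2 (10 mol%), 80 °C, 2 h
Reagents that add atoms: none
Why: Friedel–Crafts benzylation: ZnCl2 ionises the para-hydroxybenzylic chloride and the cation attacks 4-bromophenol ortho to OH, the only activated position because bromine blocks para; the large excess of 9 suppresses double alkylation and the deactivated salicylaldehyde ring does not compete.

Step 4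
Reactants: 10 5-(5-bromo-2-hydroxybenzyl)-2-hydroxybenzaldehyde
Product: 12 4-(2-hydroxybenzyl)-2-(hydroxymethyl)phenol, via bromo benzyl alcohol 11 (not isolated)
Conditions: NaBH4 (1.5 equiv), MeOH, 0 °C; then 10% Pd/C (5 mol%), NaBH4 (4 equiv), MeOH–H2O, rt; aq NH4Cl
Reagents that add atoms: none
Why: Borohydride reduction of the aldehyde, then palladium-catalysed hydrodebromination with NaBH4 as the hydride source in the same flask; under these basic conditions the salicyl alcohol C–O bond is not hydrogenolysed.

Step 5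
Reactants: 7 (S)-pinostrobin; 12 4-(2-hydroxybenzyl)-2-(hydroxymethyl)phenol (3 equiv)
Product: 16 (2S)-5-hydroxy-6,8-bis[2-hydroxy-5-(2-hydroxybenzyl)benzyl]-7-methoxy-2-phenylchroman-4-one (target), via o-quinone methide 13 (not isolated), via 8-monobenzyl flavanone 14 (not isolated), via 6-monobenzyl flavanone 15 (not isolated)
Conditions: 12 added in portions, ZnCl2 (anhydrous, 4 equiv), 1,4-dioxane, 85 °C, 16 h
Reagents that add atoms: none
Why: Biomimetic twofold Friedel–Crafts-type (Michael) addition: ZnCl2 dehydrates the salicyl alcohol to o-quinone methide 13, which is attacked by C6 and C8, the only free and strongly activated A-ring carbons (through 14 and 15), with rearomatisation; portionwise addition limits self-condensation of 12, and because no base is present the chelated 5-hydroxyflavanone does not open to the chalcone, so C2 stays S.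

## Compound list

1 | 4-methoxy-6-methyl-2H-pyran-2-one | COC1=CC(=O)OC(C)=C1 | starting material
2 | ethyl (3S)-3-hydroxy-3-phenylpropanoate | CCOC(=O)C[C@H](O)c1ccccc1 | starting material
3 | 6-(lithiomethyl)-4-methoxy-2H-pyran-2-one | [Li]CC1=CC(OC)=CC(=O)O1 | intermediate
4 | 6-[(4S)-4-hydroxy-2-oxo-4-phenylbutyl]-4-methoxy-2H-pyran-2-one | COC1=CC(=O)OC(CC(=O)C[C@H](O)c2ccccc2)=C1 | intermediate
5 | (2E)-3-methoxy-4-[(2S)-4-oxo-2-phenyl-3,4-dihydro-2H-pyran-6-yl]but-2-enoic acid | O=C(O)/C=C(/OC)CC1=CC(=O)C[C@@H](c2ccccc2)O1 | intermediate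
6 | mixed anhydride of 5 and trifluoroacetic acid | O=C(OC(=O)C(F)(F)F)/C=C(/OC)CC1=CC(=O)C[C@@H](c2ccccc2)O1 | intermediate
7 | (2S)-5-hydroxy-7-methoxy-2-phenylchroman-4-one [(S)-pinostrobin] | O=C1C[C@@H](c2ccccc2)Oc2cc(OC)cc(O)c12 | intermediate
8 | 5-(chloromethyl)-2-hydroxybenzaldehyde | O=Cc1cc(CCl)ccc1O | starting material
9 | 4-bromophenol | Oc1ccc(Br)cc1 | starting material
10 | 5-(5-bromo-2-hydroxybenzyl)-2-hydroxybenzaldehyde | O=Cc1cc(Cc2cc(Br)ccc2O)ccc1O | intermediate
11 | 4-(5-bromo-2-hydroxybenzyl)-2-(hydroxymethyl)phenol | OCc1cc(Cc2cc(Br)ccc2O)ccc1O | intermediate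
12 | 4-(2-hydroxybenzyl)-2-(hydroxymethyl)phenol | OCc1cc(Cc2ccccc2O)ccc1O | intermediate
13 | 4-(2-hydroxybenzyl)-6-methylidenecyclohexa-2,4-dien-1-one | C=C1C=C(Cc2ccccc2O)C=CC1=O | intermediate
14 | (2S)-5-hydroxy-8-[2-hydroxy-5-(2-hydroxybenzyl)benzyl]-7-methoxy-2-phenylchroman-4-one | COc1cc(O)c2c(c1Cc1cc(Cc3ccccc3O)ccc1O)O[C@H](c1ccccc1)CC2=O | intermediate
15 | (2S)-5-hydroxy-6-[2-hydroxy-5-(2-hydroxybenzyl)benzyl]-7-methoxy-2-phenylchroman-4-one | COc1c(Cc2cc(Cc3ccccc3O)ccc2O)c(O)c2c(c1)O[C@H](c1ccccc1)CC2=O | intermediate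
16 | (2S)-5-hydroxy-6,8-bis[2-hydroxy-5-(2-hydroxybenzyl)benzyl]-7-methoxy-2-phenylchroman-4-one | COc1c(Cc2cc(Cc3ccccc3O)ccc2O)c(O)c2c(c1Cc1cc(Cc3ccccc3O)ccc1O)O[C@H](c1ccccc1)CC2=O | target

## Step count and risks

Total steps: 5. Longest linear sequence: 3 (steps 1, 2, 5 or steps 3, 4, 5).

**Step 2 (ring transformation).** The acid-mediated closure of ring A is untested, and 5 could also reclose to the pyrone. The fallback sets out from 4 and closes the two rings in separate operations. Compound 4 is treated with TFA only, and the crude acid 5 is trapped with TMSCHN2 as methyl (2E)-3-methoxy-4-[(2S)-4-oxo-2-phenyl-3,4-dihydro-2H-pyran-6-yl]but-2-enoate F1, which is isolated. Ring A is then closed under base instead of acid by a vinylogous Dieckmann condensation (LiHMDS, THF, −78 → 0 °C): the doubly activated CH2 is deprotonated, pyranone C5 attacks the ester, methoxide is lost and the dienone tautomerises. This comes back to the route at 7.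

**Step 5 (double benzylation).** The arm alcohol 12 has two nucleophilic phenol rings and can consume its own quinone methide. The fallback sets out from 10 and keeps the bromine as a deactivating para-blocker through the coupling. Compound 10 is reduced with NaBH4 alone and 11 is isolated. Compound 11 is coupled with 7 under the same ZnCl2/dioxane conditions to give (2S)-6,8-bis[5-(5-bromo-2-hydroxybenzyl)-2-hydroxybenzyl]-5-hydroxy-7-methoxy-2-phenylchroman-4-one F2. Both C–Br bonds are then removed by hydrogenolysis (H2, Pd/C, NaOAc, EtOAc–MeOH, rt), which comes back to the route at 16.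

**Step 1 (Claisen with the free hydroxy ester).** The alkoxide-bearing ester may acylate the stabilised pyrone anion too slowly. The fallback sets out from 2 and changes the acyl donor. Compound 2 is silylated (TBSCl, imidazole) to ethyl (3S)-3-[(tert-butyldimethylsilyl)oxy]-3-phenylpropanoate F3. This is converted with MeNHOMe·HCl/iPrMgCl into (3S)-3-[(tert-butyldimethylsilyl)oxy]-N-methoxy-N-methyl-3-phenylpropanamide F4. The Weinreb amide acylates lithiated 1 (2.2 equiv) to give 6-[(4S)-4-[(tert-butyldimethylsilyl)oxy]-2-oxo-4-phenylbutyl]-4-methoxy-2H-pyran-2-one F5. HF·pyridine removes the silyl group and comes back to the route at 4.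

## Further compounds

F1 | step 2 | methyl (2E)-3-methoxy-4-[(2S)-4-oxo-2-phenyl-3,4-dihydro-2H-pyran-6-yl]but-2-enoate | COC(=O)/C=C(/OC)CC1=CC(=O)C[C@@H](c2ccccc2)O1
F2 | step 5 | (2S)-6,8-bis[5-(5-bromo-2-hydroxybenzyl)-2-hydroxybenzyl]-5-hydroxy-7-methoxy-2-phenylchroman-4-one | COc1c(Cc2cc(Cc3cc(Br)ccc3O)ccc2O)c(O)c2c(c1Cc1cc(Cc3cc(Br)ccc3O)ccc1O)O[C@H](c1ccccc1)CC2=O
F3 | step 1 | ethyl (3S)-3-[(tert-butyldimethylsilyl)oxy]-3-phenylpropanoate | CCOC(=O)C[C@H](O[Si](C)(C)C(C)(C)C)c1ccccc1
F4 | step 1 | (3S)-3-[(tert-butyldimethylsilyl)oxy]-N-methoxy-N-methyl-3-phenylpropanamide | CON(C)C(=O)C[C@H](O[Si](C)(C)C(C)(C)C)c1ccccc1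
F5 | step 1 | 6-[(4S)-4-[(tert-butyldimethylsilyl)oxy]-2-oxo-4-phenylbutyl]-4-methoxy-2H-pyran-2-one | COC1=CC(=O)OC(CC(=O)C[C@H](O[Si](C)(C)C(C)(C)C)c2ccccc2)=C1
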